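The vessel is closed and stirred and holds a racemate over a single-handed catalyst, and the question is how clean the right-handed substrate stands as the left-handed substrate is consumed inside 6.0 min.

| flask | left-handed substrate | right-handed substrate | gas | free catalyst | added ligand | remark | time |
|---|---|---|---|---|---|---|---|
| beta | 0.12 M | 0.12 M | 4.5 mM (held) | 0.46 mol% | 0.36 mM | run made earlier |  |
| gamma | 0.19 M | 0.19 M | 4.5 mM (held) | 0.46 mol% | 0.36 mM | run made earlier |  |
| epsilon | 0.088 M | 0.088 M | 4.5 mM (held) | 0.46 mol% | 0.18 mM | run made earlier |  |
| flask | 0.088 M | 0.088 M | 4.5 mM (held) | 0.46 mol% | 0.36 mM |  | 6.0 min |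

- beta (time / min: right-handed substrate / %, left-handed substrate / %): 0.417: 42.5, 35.5; 0.667: 38.2, 25.3; 1.33: 26.0, 7.8; 2.50: 10.8, 0; 5.00: 1.7, 1.6
- gamma (time / min: right-handed substrate / %, left-handed substrate / %): 1.00: 37.6, 22.6; 2.00: 19.0, 4.1; 3.00: 4.4, 0; 4.00: 0.4, 0; 5.00: 1.3, 0
- epsilon (time / min: right-handed substrate / %, left-handed substrate / %): 0.417: 41.6, 33.4; 1.33: 23.1, 7.4; 2.00: 13.3, 3.7; 3.00: 5.1, 0.3; 5.00: 0.1, 0.1

(each reading ± 1 percentage point)

* whether the excess of right-handed substrate over left-handed substrate among what is left of the two reaches 90% by 6.0 min (yes / no)
* the highest excess of right-handed substrate over left-handed substrate among what is left of the two up to 6.0 min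

- free catalyst is single-handed; left-handed substrate and right-handed substrate are mirror images of each other, charged as a racemate, each of them at the stated concentration
- at the start none of the gas is in solution

*What do you compare first?* I compare the two rates at one moment. I take each substrate to fall in proportion to what is left of it, so any factor common to both cancels, and what remains is the selectivity factor, the ratio of the logarithms of the fractions of own charge left, which the epsilon readings at 1.33 min put at 2.47.

*How does that comparison drift?* The rate of the left-handed substrate over that of the right-handed substrate is this factor times the ratio of their fractions left, and that ratio keeps sinking, so the excess climbs as the right-handed fraction falls. Setting the ratio of fractions to what the wanted excess demands gives 13.6%, the mark: the fraction of its own charge of right-handed substrate at which the excess reaches 90%.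

*But epsilon had half the flask's ligand?* Beta has the flask's ligand and reads 2.84 at 1.33 min, a difference I take to lie within the scatter of 1 percentage point, though I cannot lay it to the ligand or deny it, since beta's charge is also larger than epsilon's.

*Is there time?* Beta's right-handed reading at 5.00 min is 3.40% of its charge, under the mark, and by my reckoning that fraction means an excess of 98.6%, so, taking the flask, with beta's ligand on epsilon's charge, to fall at a like pace, I say yes, with a top near that figure.

The forecast also says yes but goes higher than my figure, to 99.7%, with a relative rate of about 2.5 and the words “the excess is still climbing, close to 100%”.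

The new flask answers yes with a top of 99.0%.

    reagent + free catalyst + left-handed substrate → free catalyst + left-handed product (k = 34000 M⁻² s⁻¹)
    free catalyst → spent catalyst (k = 0.00150 s⁻¹)
    gas ⇌ reagent, rate k3*(csat - [reagent]) (kL = 0.700 s⁻¹)
    reagent + free catalyst + right-handed substrate → free catalyst + right-handed product (k = 14000 M⁻² s⁻¹)
    free catalyst + added ligand ⇌ idle complex (K = 3700 M⁻¹, k = 300 M⁻¹ s⁻¹)

In the new flask the left-handed step takes reagent at 1.3 times the rate of the right-handed step at 0.941 min and at 0.013 times that rate at 6.00 min, and the flask reaches 90% at 3.50 min with 12.7% of the right-handed charge left, beside the mark of 13.6%. The gamma run crosses the same mark between 2.00 min, reading 38.0% of its right-handed charge, and 3.00 min, reading 8.80%, while the new flask ends at 6.00 min with 2.5% of its right-handed charge.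

(The numbers in the tables were computed from invented constants.)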